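**Assumption:** germacrane numbering is used (C1 ketone, C3–O–C10 furanone, 6,12-olide, C8 ester); the given SMILES corresponds to (5R,6S,7R,8S,10R), and that enantiomer is made.

## Retrosynthetic overview

1. Target ⇒ C8 methacrylation and C5 desilylation of macrocyclic alcohol 19.
2. 19 ⇒ C7–C8: intramolecular Cr(II) allylation of bromomethyl-butenolide aldehyde 18. This closes the 10-membered ring last, creates the exo-methylene and sets C7/C8.
3. 18 ⇒ C5–C6: catalytic asymmetric vinylogous Mukaiyama aldol that dearomatises 2-silyloxyfuran 14 (from furan-3-ylmethanol) with furanone enal 11. This is the key step; it forms the butenolide and sets C5/C6.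
4. 11 ⇒ Au-catalysed 5-endo cyclisation of α′-hydroxy ynone 9; C10 comes from (S)-lactic acid by Seebach dioxolanone allylation, the enyne from 2-bromoallyl alcohol.
5. Ring order: 3(2H)-furanone → butenolide (by dearomatisation) → 10-membered carbocycle (which also converts the butenolide into the α-methylene-γ-lactone).

## Route

**Step 1**
Reactants: 1 (S)-lactic acid; 2 pivalaldehyde
Product: 3 (2S,5S)-2-tert-butyl-5-methyl-1,3-dioxolan-4-one (cis)
Conditions: TsOH (cat.), H2SO4 (cat.), pentane, reflux, Dean–Stark; recrystallise at −78 °C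
Reagents that add atoms: none beyond reactant 2
Why: Acid-catalysed acetalisation (first stage of Seebach self-regeneration of stereocentres); the cis acetal is favoured and crystallises, so the lactate configuration is stored at the new acetal carbon (2S).

**Step 2**
Reactants: 3; 4 allyl bromide
Product: 5 (2S,5R)-2-tert-butyl-5-methyl-5-(prop-2-en-1-yl)-1,3-dioxolan-4-one
Conditions: LDA, THF, −78 °C; then 4, −78 → −30 °C
Reagents that add atoms: none beyond reactant 4
Why: Seebach enolate alkylation; the planar lithium enolate is allylated anti to the tert-butyl group, so allyl replaces H with net retention and creates the C10 quaternary centre as R.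

**Step 3**
Reactants: 6 2-bromoprop-2-en-1-ol; 7 ethynyltrimethylsilane
Product: 8 2-[(trimethylsilyl)ethynyl]prop-2-en-1-ol
Conditions: Pd(PPh3)2Cl2 (2 mol %), CuI (4 mol %), i-Pr2NH, THF, rt
Reagents that add atoms: none beyond reactant 7
Why: Sonogashira coupling of a 1,1-disubstituted vinyl bromide installs the C2–C3 alkyne on the C4(=C15)–C5 unit; no stereocentre is formed.

**Step 4**
Reactants: 5; 8
Product: 9 (6R)-6-hydroxy-2-(hydroxymethyl)-6-methylnona-1,8-dien-3-yn-5-one
Conditions: 8, MeLi·LiBr (2.1 equiv per 8), THF, 0 °C → rt; then 5, −78 °C; AcOH quench at −78 °C, aq. NH4Cl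
Reagents that add atoms: none
Why: Acetylide acylation; MeLi deprotonates the OH and cleaves the C–Si bond to give the alkoxide–acetylide, which adds once to the dioxolanone carbonyl (C10 has no α-H, and the tetrahedral adduct only collapses on work-up, releasing pivalaldehyde and the free tertiary alcohol), leaving C10 untouched.

**Step 5**
Reactants: 9
Product: 10 (2R)-5-(3-hydroxyprop-1-en-2-yl)-2-methyl-2-(prop-2-en-1-yl)furan-3(2H)-one
Conditions: (p-CF3C6H4)3PAuCl / AgOTf (2 mol %), toluene, rt
Reagents that add atoms: none
Why: Au(I)-catalysed 5-endo-dig cycloisomerisation of a γ-hydroxy ynone; only the tertiary C10–OH can reach the activated β-alkyne carbon (C3), giving the 3(2H)-furanone with C10 unchanged.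

**Step 6**
Reactants: 10
Product: 11 2-[(5R)-5-methyl-4-oxo-5-(prop-2-en-1-yl)-4,5-dihydrofuran-2-yl]prop-2-enal
Conditions: activated MnO2, CH2Cl2, rt; filter and use at once
Reagents that add atoms: none
Why: Neutral MnO2 oxidation is selective for the primary allylic alcohol and delivers the polymerisation-prone 2-substituted acrolein without base or acid.

**Step 7**
Reactants: 12 furan-3-ylmethanol
Product: 13 triethyl(furan-3-ylmethoxy)silane
Conditions: TESCl, imidazole, CH2Cl2, 0 °C
Reagents that add atoms: chlorotriethylsilane, CC[Si](Cl)(CC)CC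
Why: Standard O-silylation masks the future C13 oxygen as a silyl ether that later converts directly to the allylic bromide.

**Step 8**
Reactants: 13
Product: 14 triethyl({2-[(trimethylsilyl)oxy]furan-3-yl}methoxy)silane
Conditions: n-BuLi, TMEDA, THF, −78 → −40 °C; Me3SiOOSiMe3, −78 °C → rt; use crude or distilled
Reagents that add atoms: bis(trimethylsilyl) peroxide, C[Si](C)(C)OO[Si](C)(C)C
Why: CH2O-directed α-lithiation of the furan at C2 followed by electrophilic oxygenation with the silyl peroxide gives the aromatic 2-silyloxyfuran directly; low temperature without HMPA suppresses O→C silyl migration.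

**Step 9 (key step)**
Reactants: 11; 14
Product: 15 (5S)-5-{(1R)-1-hydroxy-2-[(5R)-5-methyl-4-oxo-5-(prop-2-en-1-yl)-4,5-dihydrofuran-2-yl]prop-2-en-1-yl}-3-{[(triethylsilyl)oxy]methyl}furan-2(5H)-one (C5 R, C6 S)
Conditions: cinchonidine- or cinchonine-derived N-benzyl quaternary ammonium phenoxide (10 mol %; the pseudoenantiomer that delivers the required C5/C6 configuration), THF, −78 °C; pH 4 citrate work-up (cleaves O-TMS only)
Reagents that add atoms: none
Why: Lewis-base-catalysed vinylogous Mukaiyama aldol; the furan is dearomatised by γ-attack (furan C5 = C6) on the Si face of the aldehyde (1,2-addition at −78 °C) through an open antiperiplanar ammonium-dienolate transition state. That manifold favours the erythro (unlike) adduct, which is the required 5R,6S pair, and the chiral ion pair sets the absolute sense; this selectivity is extrapolated from simpler aldehydes and silyloxyfurans.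

**Step 10**
Reactants: 15
Product: 16 the C5 O-tert-butyldimethylsilyl ether of 15
Conditions: TBSOTf, 2,6-lutidine, CH2Cl2, −78 °C
Reagents that add atoms: tert-butyldimethylsilyl triflate, CC(C)(C)[Si](C)(C)OS(=O)(=O)C(F)(F)F
Why: Silylation of the only free hydroxyl at −78 °C with a weak base avoids γ-deprotonation of the butenolide (C6 epimerisation) and distinguishes C5–O (TBS) from C13–O (TES).

**Step 11**
Reactants: 16
Product: 17 (5S)-3-(bromomethyl)-5-{(1R)-1-[(tert-butyldimethylsilyl)oxy]-2-[(5R)-5-methyl-4-oxo-5-(prop-2-en-1-yl)-4,5-dihydrofuran-2-yl]prop-2-en-1-yl}furan-2(5H)-one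
Conditions: Ph3P·Br2, CH2Cl2, 0 °C → rt
Reagents that add atoms: triphenylphosphine dibromide, BrP(Br)(c1ccccc1)(c1ccccc1)c1ccccc1
Why: Direct silyl ether → bromide conversion via an alkoxyphosphonium ion; the unhindered primary allylic TES ether reacts far faster than the hindered secondary TBS ether, and SN2 at C13 keeps the conjugated butenolide.

**Step 12**
Reactants: 17
Product: 18 2-[(2R)-5-{(1R)-1-[(5S)-4-(bromomethyl)-5-oxo-2,5-dihydrofuran-2-yl]-1-[(tert-butyldimethylsilyl)oxy]prop-2-en-2-yl}-2-methyl-3-oxo-2,3-dihydrofuran-2-yl]acetaldehyde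
Conditions: OsO4 (2 mol %), NaIO4, dioxane/H2O, rt, no amine additive; use directly
Reagents that add atoms: osmium tetroxide / sodium periodate (source of the aldehyde oxygen), O=[Os](=O)(=O)=O and [Na+].[O-]I(=O)(=O)=O
Why: Lemieux–Johnson cleavage occurs at the only isolated, electron-rich monosubstituted alkene (the other three C=C bonds are conjugated and electron-poor or hindered); base-free conditions protect the allylic bromide and avoid retro-oxa-Michael opening of the β-alkoxy aldehyde.

**Step 13**
Reactants: 18
Product: 19 (5R,6S,7R,8S,10R)-5-O-TBS-8-O-desmethacryloyl-isogoiazensolide (macrocyclic C8 alcohol)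
Conditions: CrCl2 (8 equiv), THF, rt, slow addition to 2 mM final concentration
Reagents that add atoms: none
Why: Intramolecular Nozaki–Hiyama allylation; the allyl-Cr(III) species adds through C7 to the aldehyde in a chair transition state. Bond formation anti to the C6 side chain gives the trans-lactone (7R), and the fixed E-type geometry of the cyclic allylmetal gives the anti carbinol (8S), while closing the 10-membered ring and unveiling the exo-methylene.

**Step 14**
Reactants: 19; 20 methacrylic anhydride
Product: 21 5-O-TBS-isogoiazensolide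
Conditions: Et3N, DMAP (cat.), CH2Cl2, 0 °C → rt
Reagents that add atoms: none beyond reactant 20
Why: DMAP-catalysed acylation of the only free hydroxyl (C8) installs the methacrylate with retention at C8.

**Step 15**
Reactants: 21
Product: 22 Isogoiazensolide
Conditions: HF·pyridine, THF/pyridine, 0 °C → rt
Reagents that add atoms: none
Why: Buffered fluoride desilylation frees the C5 allylic alcohol without touching the methacrylate, the α-methylene lactone or the furanone.

## Compound list

1 | (S)-lactic acid | C[C@H](O)C(=O)O | starting material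
2 | pivalaldehyde | CC(C)(C)C=O | starting material
3 | (2S,5S)-2-tert-butyl-5-methyl-1,3-dioxolan-4-one | CC(C)(C)[C@H]1O[C@@H](C)C(=O)O1 | intermediate
4 | allyl bromide | C=CCBr | starting material
5 | (2S,5R)-5-allyl-2-tert-butyl-5-methyl-1,3-dioxolan-4-one | CC(C)(C)[C@H]1O[C@@](CC=C)(C)C(=O)O1 | intermediate
6 | 2-bromoprop-2-en-1-ol | OCC(Br)=C | starting material
7 | ethynyltrimethylsilane | C#C[Si](C)(C)C | starting material
8 | 2-[(trimethylsilyl)ethynyl]prop-2-en-1-ol | OCC(=C)C#C[Si](C)(C)C | intermediate
9 | (6R)-6-hydroxy-2-(hydroxymethyl)-6-methylnona-1,8-dien-3-yn-5-one | C=CC[C@@](C)(O)C(=O)C#CC(=C)CO | intermediate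
10 | (2R)-5-(3-hydroxyprop-1-en-2-yl)-2-methyl-2-allylfuran-3(2H)-one | C=CC[C@@]1(C)OC(=CC1=O)C(=C)CO | intermediate
11 | 2-[(5R)-5-allyl-5-methyl-4-oxo-4,5-dihydrofuran-2-yl]prop-2-enal | C=CC[C@@]1(C)OC(=CC1=O)C(=C)C=O | intermediate
12 | furan-3-ylmethanol | OCc1ccoc1 | starting material
13 | triethyl(furan-3-ylmethoxy)silane | CC[Si](CC)(CC)OCc1ccoc1 | intermediate
14 | 3-[(triethylsilyloxy)methyl]-2-(trimethylsilyloxy)furan | CC[Si](CC)(CC)OCc1ccoc1O[Si](C)(C)C | intermediate
15 | vinylogous aldol adduct (C5 R-OH, C6 S, C10 R; C13-OTES) | C=CC[C@@]1(C)OC(=CC1=O)C(=C)[C@@H](O)[C@H]1OC(=O)C(CO[Si](CC)(CC)CC)=C1 | intermediate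
16 | C5-OTBS, C13-OTES butenolide | C=CC[C@@]1(C)OC(=CC1=O)C(=C)[C@@H](O[Si](C)(C)C(C)(C)C)[C@H]1OC(=O)C(CO[Si](CC)(CC)CC)=C1 | intermediate
17 | C5-OTBS α-(bromomethyl)butenolide | C=CC[C@@]1(C)OC(=CC1=O)C(=C)[C@@H](O[Si](C)(C)C(C)(C)C)[C@H]1OC(=O)C(CBr)=C1 | intermediate
18 | C8 aldehyde / C13 bromide cyclisation precursor | O=CC[C@@]1(C)OC(=CC1=O)C(=C)[C@@H](O[Si](C)(C)C(C)(C)C)[C@H]1OC(=O)C(CBr)=C1 | intermediate
19 | 5-O-TBS-8-O-desmethacryloyl-isogoiazensolide | O[C@H]1C[C@@]2(C)OC(=CC2=O)C(=C)[C@@H](O[Si](C)(C)C(C)(C)C)[C@H]2OC(=O)C(=C)[C@@H]21 | intermediate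
20 | methacrylic anhydride | C=C(C)C(=O)OC(=O)C(C)=C | starting material
21 | 5-O-TBS-isogoiazensolide | C=C(C)C(=O)O[C@H]1C[C@@]2(C)OC(=CC2=O)C(=C)[C@@H](O[Si](C)(C)C(C)(C)C)[C@H]2OC(=O)C(=C)[C@@H]21 | intermediate
22 | Isogoiazensolide | C=C(C)C(=O)O[C@H]1C[C@@]2(C)OC(=CC2=O)C(=C)[C@@H](O)[C@H]2OC(=O)C(=C)[C@@H]21 | target

## Summary

**Total steps:** 15.
**Longest linear sequence:** 12 steps (1, 2, 4, 5, 6, 9, 10, 11, 12, 13, 14, 15 from (S)-lactic acid).

**Steps most likely to fail:**

1. **Step 9 (dearomative vinylogous aldol).** Enal 11 is a polymerisable, doubly activated acceptor (1,4-addition possible), and the erythro/enantio-selectivity is extrapolated. Fallback: run the vinylogous aldol on 2-bromoacrolein in the Lewis-acid (threo) manifold, invert C5 by Mitsunobu reaction, and then build the furanone on the vinyl bromide (Sonogashira coupling with the C10 propargylic alcohol fragment, oxidation, Au cyclisation).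

2. **Step 13 (Cr-mediated macrocyclisation).** Ring strain, the wrong C7/C8 diastereomer or oligomerisation are possible. Fallback: form C7–C8 intermolecularly (In-mediated Barbier allylation of an acyclic C8 aldehyde) and close the ring at C1–C2 by intramolecular Nozaki–Hiyama–Kishi addition of an iodoalkyne to a C1 aldehyde, then oxidise and form the furanone by transannular Au-catalysed cyclisation.

3. **Step 12 (chemoselective alkene cleavage).** Over-oxidation of the C4=C15 or furanone alkenes, loss of the allylic bromide or β-elimination of the aldehyde are possible. Fallback: cleave the allyl group at the dioxolanone stage (5) and carry C8 as a cyclic acetal through the non-Lewis-acidic aldol, releasing the aldehyde with mild acid just before cyclisation.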